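## Analysis of the target

The target 32 is a xenicane-type tricycle. Ring A is a nine-membered carbocycle (C4a–C5–C6–C7–C8–C9–C10–C11–C11a). It is trans-fused at C4a/C11a to ring B, a six-membered cyclic acetal (C11a–C1–O2–C3–C4–C4a). Ring B shares the C3–C4 bond with ring C, a 2,5-dihydrofuran (C3–C4=C12–C13–O), and C13 carries a C14 secondary and C15 tertiary diol.

There are eight stereocentres. C13 and C14 form an erythro pair that can be taken from the chiral pool. C3 is fixed by the ring fusion: a chair ring B with equatorial ring A bonds and a planar ring C puts H3 axial and cis to H4a. C4a and C11a are trans. C7 (tertiary carbinol), C8 and C9 (cis-epoxide on the same face as the C7 hydroxyl) must be related to C4a/C11a across a flexible nine-membered ring, and this is the hardest relation to control.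

The sensitive groups are the allylic acetal at C3, which ionises under acid and can aromatise to a furan; the 2,3-epoxy tertiary alcohol, which is open to Payne migration and to acid-induced transannular opening; and the C11=C19 exocyclic olefin. The medium ring is costly to close by cyclisation.

The strategy rests on one feature of ring A: C7 and C11 are both carbonyl-derived and 1,5-related through C8, C9 and C10, with C8/C9 at the olefin oxidation level. This is the pattern left when a two-carbon unit is inserted into a seven-membered 1,3-dione by [2+2] photocycloaddition and retro-aldol cleavage.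

## Retrosynthetic reasoning

**32 from 31.** Only the two silyl ethers on O14 and O15 are removed last. The finished acetal and epoxy alcohol then meet nothing but a desilylating agent, and all eight stereocentres are already present in 31.

**31 from lactol 30 and butenolide mesylate 29.** Ring B is opened at the O2–C1 bond, not at C3–O2. The forward reaction is then an SN2 attack of the lactol oxygen of 30 on a C1 mesylate. No oxocarbenium ion is formed, which is the species that would lose H13 and give a furan. Lactol 30 comes from 1,2-reduction of butenolide 29, so C3 enters at the carboxyl level and O13 is already bonded to it.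

**29 from the hydroxy γ-lactone 27 and aldol adduct 25.** The C4=C12 olefin is cut back to a C12 hydroxyl β to the lactone carbonyl. Elimination inside the five-membered lactone can only give the endocyclic olefin, so no alkylidene geometry has to be controlled. Lactone 27 arises from 25 by acyl transfer from O2 to O13. This transfer also frees the C1 hydroxyl, so ring B of 25 serves as the protecting group for C1.

**25 from lactone 18 and aldehyde 24.** The C4–C12 bond is cut as an aldol. C4 is the only enolisable position of 18 once ring A carries no carbonyl, and 24 brings C12–C15 with both side-chain stereocentres. O13 must be unmasked independently of O14 and O15, so 24 carries a triethylsilyl group on O13 and tert-butyldimethylsilyl groups on O14 and O15.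

**24 from 2,3-O-isopropylidene-D-erythronolactone 19, through 20–23.** The lactone carbonyl of 19 becomes C15 by double methyl addition and the lactone CH2–O becomes C12. C13 and C14 are carried over unchanged. The acetal is removed on the small tetraol 21, where acid is harmless. O13 is then told apart from O14 by the steric difference between an ordinary and a neopentylic secondary hydroxyl.

**18 from the ene-dione 13, through 14–17.** Three functional-group changes are cut on ring A. The epoxide goes back to the Z-olefin of 15 by hydroxyl-directed epoxidation. The C7 carbinol goes back to the enone of 14 by methyl addition. The C11 methylene goes back to the saturated ketone of 13. Methylenation has to come first because the C10 methylene of 13 lies between a ketone and an enone and tolerates no basic reagent. The δ-lactone of 18 is closed from the C1 silyl ether and the methyl ester only after these steps.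

**13 from the vinylogous ester 9 and acetylene 10.** The C7–C8 and C9–C10 bonds are cut, and ring A contracts to a cycloheptenone by re-forming C7–C10. In the forward direction 10 adds across C7=C10 of 9, and removal of the 4-methoxybenzyl group lets the cyclobutenol open by retro-aldol. The benzyl group sits on O7, so C7 becomes the enone carbonyl and C11 the saturated one. This places the olefin at C8=C9, where the epoxide is needed. The disconnection is made here because it turns a nine-membered ring closure into a strain-driven ring expansion of an easily made seven-membered ring.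

**9 from cycloheptane-1,3-dione 1 and dimethyl malonate 4, through 2, 3 and 5–8.** C1 is attached to C11a by an aldol at the α′ position of the vinylogous ester, and C4 to C4a by asymmetric Michael addition of 4 to the cross-conjugated dienone 3. Dienone 3 comes from 2 by dehydrogenation and 2 from 1. The malonate is kept through the hydroxymethylation, where its enolate masks the ester α-position, and is cut down to the acetate only afterwards.

## Alternatives that were turned down

**Alternative 1: conjugate addition–aldol on a δ-lactone.** Ring B is disconnected as an unsaturated δ-lactone that already carries the C11a substituent (C11 with its methylene, C10 and a silylated C8≡C9 alkyne). In the forward step an organocopper reagent carrying C5–C7 as a ketal-masked methyl ketone adds to C4a, and the enolate is trapped by a C12 aldehyde, giving the trisubstituted lactone A1.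

- For: two C–C bonds (C4a–C5, C4–C12) form in one flask, and the trans C4a/C11a relation follows from addition anti to the C11a substituent. On this relation it is as strong as the chosen route, and it gets there in fewer steps.
- Against: ring A is still open in A1. It would have to be closed between C7 and C8 by intramolecular addition of an alkyne-derived nucleophile to a methyl ketone. This is a nine-membered ring closure against entropy and transannular strain, with no control at C7 and a Z-olefin still to be made from the alkyne. A1 also carries O13 and O14 in one acetonide, so ring C could only be closed after an acid deprotection.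
- Comparison: the chosen route gives up this convergence but forms the medium ring by fragmentation of a strained bicycle, with the Z-olefin built in.

**Alternative 2: carbonylative butenolide closure.** Ring C is cut at C3–C4 and C3–O, with C3 coming from CO. Pd(PPh3)4 (zerovalent palladium) inserts into the C4–I bond of a Z-iodoalkenol, CO inserts, and the C13 hydroxyl captures the acylpalladium to give butenolide A2.

- For: the butenolide forms in one step with the olefin endocyclic by construction and no enolate chemistry at C4. On ring C it is stronger than the chosen route, which needs an aldol, an acyl transfer and an elimination.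
- Against: it presupposes a finished ring A with the Z-olefin and the C7 carbinol, so the main problem of the molecule is left to other chemistry. It needs a regio- and stereodefined vinyl iodide at a hindered, α-branched carbon. A2 carries O14/O15 as an acetonide that must later be removed by acid next to the acetal.
- Comparison: the chosen route spends more steps on ring C, but its key step delivers ring A with both carbonyl handles differentiated.

**Alternative 3: ruthenium Alder-ene closure of ring A.** Ring A is cut at C10–C11. [CpRu(MeCN)3]PF6 couples a terminal alkyne on C11a with the terminal olefin of the C4a chain, forming C10–C11 and leaving the C11 methylene and the C8=C9 olefin in the tricyclic ene A3.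

- For: rings B and C and the C7 carbinol can be made on open-chain material, where C7 can be set by reagent control. On control of C7 and on convergence it is stronger than the chosen route. The ring closure is atom-economical and installs both ring A olefins at once.
- Against: it is a direct nine-membered ring closure. The metallacycle must give the branched regiochemistry and a Z-olefin inside the ring, where the intermolecular reaction normally gives E. The cationic ruthenium catalyst meets the ionisable allylic acetal and a free tertiary alcohol.
- Comparison: the chosen route accepts an uncertain facial selectivity at C7, but its ring formation is driven by release of cyclobutene strain, and the cis geometry of the cyclobutene guarantees the Z-olefin.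

Key step: step 7

Assumption: compound 19 is the (3aR,6aR) enantiomer drawn by its SMILES, and the (S)-binaphthoxide catalyst of step 3 is assumed to induce in the sense known for simple cycloalkenones (ligand and adduct carrying the same descriptor); if the sense is reversed on this dienone, the (R)-ligand is used.

## Route

Step 1
Reactants: 1 cycloheptane-1,3-dione
Product: 2 3-[(4-methoxybenzyl)oxy]cyclohept-2-en-1-one
Conditions: 4-MeOC6H4CH2OH (1.2 equiv), p-TsOH·H2O (cat.), PhH, reflux, Dean–Stark
Reagents that add atoms: 4-methoxybenzyl alcohol, COc1ccc(CO)cc1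
Why: Acid-catalysed vinylogous esterification of a cyclic 1,3-dione with azeotropic removal of water; the dione is symmetric, so only one enol ether can form.

Step 2
Reactants: 2 3-[(4-methoxybenzyl)oxy]cyclohept-2-en-1-one
Product: 3 3-[(4-methoxybenzyl)oxy]cyclohepta-2,6-dien-1-one
Conditions: LiN(iPr)2 (LDA), THF, −78 °C; then PhS(Cl)=NtBu, −78 °C
Reagents that add atoms: none
Why: Kinetic deprotonation of a vinylogous ester occurs at the α′ carbon (C11a), and the lithium enolate is dehydrogenated in one pot by the sulfinimidoyl chloride through S–C bond formation and syn elimination (Mukaiyama dehydrogenation), giving the cross-conjugated dienone with the new C11a=C4a olefin.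

Step 3
Reactants: 3 3-[(4-methoxybenzyl)oxy]cyclohepta-2,6-dien-1-one; 4 dimethyl malonate
Product: 5 dimethyl 2-[(1S)-5-[(4-methoxybenzyl)oxy]-3-oxocyclohept-4-en-1-yl]malonate
Conditions: LiAl[(S)-binaphthoxide]2 (10 mol %, from LiAlH4 and (S)-BINOL 1:2), KOtBu (9 mol %), 4 Å MS, THF, rt
Reagents that add atoms: none
Why: Catalytic asymmetric Michael addition of a malonate to a cyclic enone with a lithium–aluminium binaphthoxide that binds both the ketone and the malonate enolate and delivers the nucleophile to one face of C4a, setting that centre as (S); the alkoxy-bearing C7 terminus is deactivated as a vinylogous ester, so only the C11a=C4a olefin accepts the nucleophile.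

Step 4
Reactants: 5 dimethyl 2-[(1S)-5-[(4-methoxybenzyl)oxy]-3-oxocyclohept-4-en-1-yl]malonate
Product: 6 dimethyl 2-[(1S,2S)-2-(hydroxymethyl)-5-[(4-methoxybenzyl)oxy]-3-oxocyclohept-4-en-1-yl]malonate
Conditions: LiN(iPr)2 (2.2 equiv), THF, −78 °C; CH2O (monomeric, THF solution), −78 °C; aq. NH4Cl at −78 °C
Reagents that add atoms: formaldehyde, C=O
Why: The first equivalent of base turns the malonate into its enolate, which masks the ester α-position, and the second forms the α′ ketone enolate at C11a; this more reactive enolate undergoes aldol addition to formaldehyde anti to the bulky C4a substituent, setting the trans C4a/C11a relation.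

Step 5
Reactants: 6 dimethyl 2-[(1S,2S)-2-(hydroxymethyl)-5-[(4-methoxybenzyl)oxy]-3-oxocyclohept-4-en-1-yl]malonate
Product: 7 dimethyl 2-[(1S,2S)-2-{[(tert-butyldimethylsilyl)oxy]methyl}-5-[(4-methoxybenzyl)oxy]-3-oxocyclohept-4-en-1-yl]malonate
Conditions: TBSCl, imidazole, DMF, 0 °C to rt
Reagents that add atoms: tert-butyldimethylsilyl chloride, CC(C)(C)[Si](C)(C)Cl
Why: Standard silylation of a primary alcohol; it is done at once so that the β-hydroxy ketone can neither dehydrate nor lactonise onto the malonate.

Step 6
Reactants: 7 dimethyl 2-[(1S,2S)-2-{[(tert-butyldimethylsilyl)oxy]methyl}-5-[(4-methoxybenzyl)oxy]-3-oxocyclohept-4-en-1-yl]malonate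
Product: 9 methyl 2-[(1R,2S)-2-{[(tert-butyldimethylsilyl)oxy]methyl}-5-[(4-methoxybenzyl)oxy]-3-oxocyclohept-4-en-1-yl]acetate, via malonic half-ester 8 (not isolated)
Conditions: KOH (1.1 equiv), THF–H2O, 0 °C; cold dilute HCl to pH 4, extraction; then Cu2O (cat.), MeCN, 80 °C
Reagents that add atoms: none
Why: Selective monosaponification of the malonate followed by mild copper-catalysed decarboxylation of the half-acid leaves the methyl acetate arm; a halide-mediated dealkoxycarbonylation is avoided because its nucleophile would also dealkylate the benzylic vinylogous ester and its temperature would endanger the β-silyloxy ketone.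

Step 7
Reactants: 9 methyl 2-[(1R,2S)-2-{[(tert-butyldimethylsilyl)oxy]methyl}-5-[(4-methoxybenzyl)oxy]-3-oxocyclohept-4-en-1-yl]acetate; 10 acetylene
Product: 13 methyl 2-[(1R,2S,5Z)-2-{[(tert-butyldimethylsilyl)oxy]methyl}-3,7-dioxocyclonon-5-en-1-yl]acetate, via cyclobutene photoadduct 11 (not isolated), via cyclobutenol 12 (not isolated)
Conditions: C2H2-saturated CH2Cl2 (slow C2H2 stream), hν (medium-pressure Hg lamp, uranium-glass filter, λ > 330 nm), −70 °C; N2 purge; then DDQ (1.2 equiv), CH2Cl2–pH 7 phosphate buffer, 0 °C
Reagents that add atoms: none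
Why: De Mayo reaction: the n,π* excited (triplet) vinylogous ester adds acetylene across C7=C10 through a 1,4-biradical that collapses to the cyclobutene 11 (bonds C7–C8 and C9–C10), the four-membered ring closing by radical recombination. DDQ then abstracts the benzylic hydride of the 4-methoxybenzyl ether, water gives the hemiacetal, and loss of 4-methoxybenzaldehyde frees the β-hydroxy ketone 12. Retro-aldol cleavage of the shared C7–C10 bond, driven by release of cyclobutene strain, expands the seven-membered ring to the nine-membered ring A, so ring A is formed by fragmentation and not by cyclisation. The dienol formed is protonated at C10 to give 13. The closest known reactions are de Mayo ring expansions of five- and six-membered 1,3-dione enol derivatives with alkenes and with acetylene. No stereocentre is created in 13 (the two ring-fusion centres of 11 are destroyed), the cis geometry of the cyclobutene fixes the Z-olefin, and C4a and C11a are untouched. The step needs three selectivities: the position of the olefin, secured by the benzyl group on O7; cycloaddition over enone twisting and dimerisation, helped by dilution and a large excess of acetylene at low temperature; and neutral unmasking, which prevents double-bond migration through the acidic C10 methylene, transannular aldol reaction of the 1,5-dione and epimerisation or β-elimination at C11a. Compound 13 is carried on at once.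

Step 8
Reactants: 13 methyl 2-[(1R,2S,5Z)-2-{[(tert-butyldimethylsilyl)oxy]methyl}-3,7-dioxocyclonon-5-en-1-yl]acetate
Product: 14 methyl 2-[(1R,2R,5Z)-2-{[(tert-butyldimethylsilyl)oxy]methyl}-3-methylidene-7-oxocyclonon-5-en-1-yl]acetate
Conditions: Zn, CH2Br2, TiCl4 (pre-formed reagent), THF–CH2Cl2, 0 °C
Reagents that add atoms: dibromomethane, BrCBr
Why: Non-basic zinc–titanium methylenation (Takai–Lombardo): the isolated C11 ketone is more electrophilic than the conjugated C7 enone and the ester, and the reagent neither enolises the acidic C10 methylene nor epimerises C11a.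

Step 9
Reactants: 14 methyl 2-[(1R,2R,5Z)-2-{[(tert-butyldimethylsilyl)oxy]methyl}-3-methylidene-7-oxocyclonon-5-en-1-yl]acetate
Product: 15 methyl 2-[(1R,2R,5Z,7S)-2-{[(tert-butyldimethylsilyl)oxy]methyl}-7-hydroxy-7-methyl-3-methylidenecyclonon-5-en-1-yl]acetate
Conditions: MeLi, CeCl3 (anhydrous), THF, −78 °C
Reagents that add atoms: methyllithium, [Li]C
Why: 1,2-Addition of the weakly basic organocerium reagent MeCeCl2 to the enone carbonyl, faster than attack on the methyl ester at −78 °C and without deprotonation of the doubly allylic C10. Peripheral attack on the conformer that turns the C7 oxygen to the face opposite the C4a acetate arm would set (7S); this facial bias is an expectation and not a certainty.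

Step 10
Reactants: 15 methyl 2-[(1R,2R,5Z,7S)-2-{[(tert-butyldimethylsilyl)oxy]methyl}-7-hydroxy-7-methyl-3-methylidenecyclonon-5-en-1-yl]acetate
Product: 16 the 8,9-cis-epoxide of 15 with the oxygen syn to the C7 hydroxyl (7S,8R,9R, target numbering)
Conditions: VO(acac)2 (cat.), tBuOOH (decane solution), CH2Cl2, 0 °C to rt
Reagents that add atoms: tert-butyl hydroperoxide, CC(C)(C)OO
Why: Hydroxyl-directed epoxidation: the vanadate ester of the tertiary allylic alcohol delivers oxygen to the face of C8=C9 syn to the C7 oxygen, the usual outcome for medium-ring Z-cycloalkenols, which sets (8R,9R) from (7S); the remote C11 methylene has no directing hydroxyl within reach and is left.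

Step 11
Reactants: 16 the 8,9-cis-epoxide of 15
Product: 18 ring B δ-lactone (C1–O2–C3(=O)–C4, trans-fused to ring A) carrying the 7-hydroxy-8,9-epoxide and the C11 methylene, via C1 hydroxy ester 17 (not isolated)
Conditions: Bu4NF, THF, 0 °C to rt; aq. NH4Cl
Reagents that add atoms: none
Why: Fluoride desilylation frees the C1 alkoxide, which closes the six-membered lactone onto the methyl ester (6-exo-trig acyl substitution); ring B is then in place at the lactone level, and C1 is protected until the acyl transfer of step 18.

Step 12
Reactants: 19 2,3-O-isopropylidene-D-erythronolactone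
Product: 20 2-[(4R,5R)-5-(hydroxymethyl)-2,2-dimethyl-1,3-dioxolan-4-yl]propan-2-ol
Conditions: MeMgBr (3 equiv), THF, 0 °C to rt; aq. NH4Cl
Reagents that add atoms: methylmagnesium bromide, C[Mg]Br
Why: Double Grignard addition to the lactone carbonyl gives the C15 tertiary carbinol and frees the C12 primary alcohol; C13 and C14 keep their configuration because no bond to them is touched.

Step 13
Reactants: 20 2-[(4R,5R)-5-(hydroxymethyl)-2,2-dimethyl-1,3-dioxolan-4-yl]propan-2-ol
Product: 21 (2R,3R)-4-methylpentane-1,2,3,4-tetrol
Conditions: Dowex 50W (H+ form), MeOH–H2O, 40 °C; filtration, evaporation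
Reagents that add atoms: none
Why: Acid-catalysed acetal hydrolysis on a robust small molecule, placed here so that no acid is needed later on the coupled material.

Step 14
Reactants: 21 (2R,3R)-4-methylpentane-1,2,3,4-tetrol
Product: 22 (3R,4R)-2-methyl-4,5-bis[(triethylsilyl)oxy]pentane-2,3-diol
Conditions: Et3SiCl (2.05 equiv), imidazole, DMF, −40 to −20 °C
Reagents that add atoms: chlorotriethylsilane, CC[Si](CC)(CC)Cl
Why: Rate-controlled silylation: the primary C12 hydroxyl and the unhindered secondary C13 hydroxyl react before the neopentylic C14 hydroxyl and the tertiary C15 hydroxyl, which tells O13 (the future lactone oxygen) apart from O14.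

Step 15
Reactants: 22 (3R,4R)-2-methyl-4,5-bis[(triethylsilyl)oxy]pentane-2,3-diol
Product: 23 (2R,3R)-3,4-bis[(tert-butyldimethylsilyl)oxy]-4-methyl-1,2-bis[(triethylsilyl)oxy]pentane
Conditions: TBSOTf (3 equiv), 2,6-lutidine, CH2Cl2, 0 °C to rt
Reagents that add atoms: tert-butyldimethylsilyl triflate, CC(C)(C)[Si](C)(C)OS(=O)(=O)C(F)(F)F
Why: Silyl triflate silylation of the hindered secondary and the tertiary hydroxyl; these bulkier silyl ethers outlast the later selective removal of the triethylsilyl group on O13.

Step 16
Reactants: 23 (2R,3R)-3,4-bis[(tert-butyldimethylsilyl)oxy]-4-methyl-1,2-bis[(triethylsilyl)oxy]pentane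
Product: 24 (2S,3R)-3,4-bis[(tert-butyldimethylsilyl)oxy]-4-methyl-2-[(triethylsilyl)oxy]pentanal
Conditions: (COCl)2, DMSO, CH2Cl2, −78 to −40 °C; then Et3N, −78 to 0 °C
Reagents that add atoms: none
Why: Under Swern conditions a primary triethylsilyl ether is cleaved and oxidised in one operation while secondary and tertiary silyl ethers persist, so the α-silyloxy aldehyde is obtained without a separate deprotection; it is used at once to keep C13 intact.

Step 17
Reactants: 18 ring B δ-lactone; 24 (2S,3R)-3,4-bis[(tert-butyldimethylsilyl)oxy]-4-methyl-2-[(triethylsilyl)oxy]pentanal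
Product: 25 aldol adduct: lactone 18 bearing at C4 the C12 carbinol chain CH(OH)–C13H(OSiEt3)–C14H(OTBS)–C15Me2(OTBS) (mixture at C4 and C12)
Conditions: LiN(iPr)2 (2.2 equiv), THF, −78 °C; then 24; AcOH at −78 °C
Reagents that add atoms: none
Why: Lithium lactone enolate aldol addition forms the C4–C12 bond (the second equivalent of base only forms the inert C7 alkoxide); the configurations at C4 and C12 do not matter because both carbons become sp2 in step 19.

Step 18
Reactants: 25 aldol adduct
Product: 27 β-hydroxy γ-lactone (O13–C3(=O)–C4–C12(OH)–C13) with free C1 hydroxyl, via C13 alcohol 26 (not isolated)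
Conditions: Bu4NF–AcOH (1:1), THF, 0 °C; then Et3N, DMAP (cat.), CH2Cl2, rt
Reagents that add atoms: none
Why: Buffered fluoride removes the triethylsilyl group selectively beside the two bulkier silyl ethers, and amine-catalysed acyl transfer from the six-membered to the thermodynamically preferred five-membered lactone (translactonisation) moves the carboxyl onto O13 and releases the C1 hydroxyl; the buffer suppresses alkoxide-driven silyl migration and retro-aldol cleavage.

Step 19
Reactants: 27 β-hydroxy γ-lactone
Product: 29 butenolide (O13–C3(=O)–C4=C12–C13) with C1 methanesulfonate, via bis-mesylate 28 (not isolated)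
Conditions: MsCl (3 equiv), Et3N (8 equiv), CH2Cl2, −20 °C to rt
Reagents that add atoms: methanesulfonyl chloride, CS(=O)(=O)Cl
Why: The C12 and C1 hydroxyls are both mesylated, but only the C12 mesylate is β to the lactone carbonyl, so amine-induced E1cB elimination gives the endocyclic C4=C12 butenolide with no olefin geometry to control, while the C1 mesylate is kept as the leaving group for ring B. The hindered tertiary C7 hydroxyl should stay free, and the weak base avoids epimerising the γ-centre C13.

Step 20
Reactants: 29 butenolide with C1 methanesulfonate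
Product: 30 lactol (C3 hemiacetal of ring C, both anomers) with C1 methanesulfonate
Conditions: iBu2AlH (2.5 equiv), CH2Cl2, −78 °C; MeOH, aq. KNa tartrate
Reagents that add atoms: none
Why: 1,2-Reduction of an α,β-unsaturated γ-lactone to the lactol at low temperature, stopped there by a neutral work-up; the mesylate, the silyl ethers and the epoxide are not reduced under these conditions.

Step 21
Reactants: 30 lactol with C1 methanesulfonate
Product: 31 tricyclic acetal (rings A, B and C of the target) with O14 and O15 as tert-butyldimethylsilyl ethers
Conditions: KN(SiMe3)2 (1.05 equiv), THF, −78 to 0 °C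
Reagents that add atoms: none
Why: Intramolecular anomeric O-alkylation, the reaction type that turns 6-O-sulfonyl hexoses into 1,6-anhydro sugars: the lactolate oxygen displaces the primary mesylate in a 6-exo-tet closure of ring B, so no oxocarbenium ion and no furan can form. The lactol anomers interconvert through the open Z-hydroxy enal, and only the anomer that closes through a chair with equatorial ring A bonds and H3 axial, cis to H4a, reacts, which sets (3S); one equivalent of base deprotonates the lactol and not the tertiary C7 hydroxyl.

Step 22
Reactants: 31 tricyclic acetal bis-silyl ether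
Product: 32 the target, (3S,4aS,7S,8R,9R,11aR,13R,14R) in the numbering used here
Conditions: Bu4NF (4 equiv), THF, 0 °C to rt; aq. NH4Cl
Reagents that add atoms: none
Why: Fluoride cleavage of the secondary and the tertiary silyl ether (the tertiary group can leave after migration to the freed neighbouring oxygen); no acid touches the allylic acetal or the epoxide.

## Compound list

1 | cycloheptane-1,3-dione | O=C1CCCCC(=O)C1 | starting material
2 | 3-[(4-methoxybenzyl)oxy]cyclohept-2-en-1-one | O=C1C=C(OCc2ccc(OC)cc2)CCCC1 | intermediate
3 | 3-[(4-methoxybenzyl)oxy]cyclohepta-2,6-dien-1-one | O=C1C=C(OCc2ccc(OC)cc2)CCC=C1 | intermediate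
4 | dimethyl malonate | COC(=O)CC(=O)OC | starting material
5 | dimethyl 2-[(1S)-5-[(4-methoxybenzyl)oxy]-3-oxocyclohept-4-en-1-yl]malonate | O=C1C=C(OCc2ccc(OC)cc2)CC[C@H](C(C(=O)OC)C(=O)OC)C1 | intermediate
6 | dimethyl 2-[(1S,2S)-2-(hydroxymethyl)-5-[(4-methoxybenzyl)oxy]-3-oxocyclohept-4-en-1-yl]malonate | O=C1C=C(OCc2ccc(OC)cc2)CC[C@H](C(C(=O)OC)C(=O)OC)[C@H]1CO | intermediate
7 | dimethyl 2-[(1S,2S)-2-{[(tert-butyldimethylsilyl)oxy]methyl}-5-[(4-methoxybenzyl)oxy]-3-oxocyclohept-4-en-1-yl]malonate | O=C1C=C(OCc2ccc(OC)cc2)CC[C@H](C(C(=O)OC)C(=O)OC)[C@H]1CO[Si](C)(C)C(C)(C)C | intermediate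
8 | malonic half-ester of 7 (one ester hydrolysed, both epimers at the malonyl carbon) | O=C1C=C(OCc2ccc(OC)cc2)CC[C@H](C(C(=O)O)C(=O)OC)[C@H]1CO[Si](C)(C)C(C)(C)C | intermediate (not isolated)
9 | methyl 2-[(1R,2S)-2-{[(tert-butyldimethylsilyl)oxy]methyl}-5-[(4-methoxybenzyl)oxy]-3-oxocyclohept-4-en-1-yl]acetate | O=C1C=C(OCc2ccc(OC)cc2)CC[C@H](CC(=O)OC)[C@H]1CO[Si](C)(C)C(C)(C)C | intermediate (key-step precursor)
10 | acetylene | C#C | starting material
11 | methyl 2-[(3S,4R)-3-{[(tert-butyldimethylsilyl)oxy]methyl}-7-[(4-methoxybenzyl)oxy]-2-oxobicyclo[5.2.0]non-8-en-4-yl]acetate (ring-fusion centres unassigned) | O=C1C2C=CC2(OCc3ccc(OC)cc3)CC[C@H](CC(=O)OC)[C@H]1CO[Si](C)(C)C(C)(C)C | intermediate (not isolated)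
12 | methyl 2-[(3S,4R)-3-{[(tert-butyldimethylsilyl)oxy]methyl}-7-hydroxy-2-oxobicyclo[5.2.0]non-8-en-4-yl]acetate | O=C1C2C=CC2(O)CC[C@H](CC(=O)OC)[C@H]1CO[Si](C)(C)C(C)(C)C | intermediate (not isolated)
13 | methyl 2-[(1R,2S,5Z)-2-{[(tert-butyldimethylsilyl)oxy]methyl}-3,7-dioxocyclonon-5-en-1-yl]acetate | O=C1C/C=C\C(=O)CC[C@H](CC(=O)OC)[C@H]1CO[Si](C)(C)C(C)(C)C | intermediate (key-step product)
14 | methyl 2-[(1R,2R,5Z)-2-{[(tert-butyldimethylsilyl)oxy]methyl}-3-methylidene-7-oxocyclonon-5-en-1-yl]acetate | C=C1C/C=C\C(=O)CC[C@H](CC(=O)OC)[C@H]1CO[Si](C)(C)C(C)(C)C | intermediate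
15 | methyl 2-[(1R,2R,5Z,7S)-2-{[(tert-butyldimethylsilyl)oxy]methyl}-7-hydroxy-7-methyl-3-methylidenecyclonon-5-en-1-yl]acetate | C=C1C/C=C\[C@@](C)(O)CC[C@H](CC(=O)OC)[C@H]1CO[Si](C)(C)C(C)(C)C | intermediate
16 | 8,9-cis-epoxide of 15, oxygen syn to the C7 hydroxyl (7S,8R,9R) | C=C1C[C@H]2O[C@H]2[C@@](C)(O)CC[C@H](CC(=O)OC)[C@H]1CO[Si](C)(C)C(C)(C)C | intermediate
17 | C1 alcohol of 16 (hydroxy methyl ester) | C=C1C[C@H]2O[C@H]2[C@@](C)(O)CC[C@H](CC(=O)OC)[C@H]1CO | intermediate (not isolated)
18 | ring B δ-lactone, trans-fused, with 7-hydroxy-7-methyl, 8,9-epoxide and C11 methylene | C=C1C[C@H]2O[C@H]2[C@@](C)(O)CC[C@@H]2CC(=O)OC[C@@H]12 | intermediate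
19 | 2,3-O-isopropylidene-D-erythronolactone, (3aR,6aR) | O=C1OC[C@H]2OC(C)(C)O[C@@H]12 | starting material
20 | 2-[(4R,5R)-5-(hydroxymethyl)-2,2-dimethyl-1,3-dioxolan-4-yl]propan-2-ol | OC[C@H]1OC(C)(C)O[C@H]1C(C)(C)O | intermediate
21 | (2R,3R)-4-methylpentane-1,2,3,4-tetrol | OC[C@@H](O)[C@@H](O)C(C)(C)O | intermediate
22 | (3R,4R)-2-methyl-4,5-bis[(triethylsilyl)oxy]pentane-2,3-diol | CC[Si](CC)(CC)OC[C@@H](O[Si](CC)(CC)CC)[C@@H](O)C(C)(C)O | intermediate
23 | (2R,3R)-3,4-bis[(tert-butyldimethylsilyl)oxy]-4-methyl-1,2-bis[(triethylsilyl)oxy]pentane | CC[Si](CC)(CC)OC[C@@H](O[Si](CC)(CC)CC)[C@@H](O[Si](C)(C)C(C)(C)C)C(C)(C)O[Si](C)(C)C(C)(C)C | intermediate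
24 | (2S,3R)-3,4-bis[(tert-butyldimethylsilyl)oxy]-4-methyl-2-[(triethylsilyl)oxy]pentanal | O=C[C@@H](O[Si](CC)(CC)CC)[C@@H](O[Si](C)(C)C(C)(C)C)C(C)(C)O[Si](C)(C)C(C)(C)C | intermediate
25 | aldol adduct of 18 and 24 (C4–C12 bond, C12 hydroxyl; epimers at C4 and C12) | C=C1C[C@H]2O[C@H]2[C@@](C)(O)CC[C@@H]2C(C(O)[C@@H](O[Si](CC)(CC)CC)[C@@H](O[Si](C)(C)C(C)(C)C)C(C)(C)O[Si](C)(C)C(C)(C)C)C(=O)OC[C@@H]12 | intermediate
26 | C13 alcohol of 25 (δ-lactone still on O2) | C=C1C[C@H]2O[C@H]2[C@@](C)(O)CC[C@@H]2C(C(O)[C@@H](O)[C@@H](O[Si](C)(C)C(C)(C)C)C(C)(C)O[Si](C)(C)C(C)(C)C)C(=O)OC[C@@H]12 | intermediate (not isolated)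
27 | β-hydroxy γ-lactone on O13 with free C1 hydroxyl | C=C1C[C@H]2O[C@H]2[C@@](C)(O)CC[C@H](C2C(O)[C@H]([C@@H](O[Si](C)(C)C(C)(C)C)C(C)(C)O[Si](C)(C)C(C)(C)C)OC2=O)[C@H]1CO | intermediate
28 | C1,C12-bis(methanesulfonate) of 27 | C=C1C[C@H]2O[C@H]2[C@@](C)(O)CC[C@H](C2C(OS(C)(=O)=O)[C@H]([C@@H](O[Si](C)(C)C(C)(C)C)C(C)(C)O[Si](C)(C)C(C)(C)C)OC2=O)[C@H]1COS(C)(=O)=O | intermediate (not isolated)
29 | ring C butenolide with C1 methanesulfonate | C=C1C[C@H]2O[C@H]2[C@@](C)(O)CC[C@H](C2=C[C@H]([C@@H](O[Si](C)(C)C(C)(C)C)C(C)(C)O[Si](C)(C)C(C)(C)C)OC2=O)[C@H]1COS(C)(=O)=O | intermediate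
30 | ring C lactol (C3 hemiacetal, both anomers) with C1 methanesulfonate | C=C1C[C@H]2O[C@H]2[C@@](C)(O)CC[C@H](C2=C[C@H]([C@@H](O[Si](C)(C)C(C)(C)C)C(C)(C)O[Si](C)(C)C(C)(C)C)OC2O)[C@H]1COS(C)(=O)=O | intermediate
31 | 14,15-bis-O-(tert-butyldimethylsilyl) ether of the target | C=C1C[C@H]2O[C@H]2[C@@](C)(O)CC[C@@H]2C3=C[C@H]([C@@H](O[Si](C)(C)C(C)(C)C)C(C)(C)O[Si](C)(C)C(C)(C)C)O[C@@H]3OC[C@@H]12 | intermediate
32 | CNP0281409.2, (3S,4aS,7S,8R,9R,11aR,13R,14R) | C=C1C[C@H]2O[C@H]2[C@@](C)(O)CC[C@@H]2C3=C[C@H]([C@@H](O)C(C)(C)O)O[C@@H]3OC[C@@H]12 | target

## Step count and least certain steps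

Total: 22 steps. The longest linear sequence is 17 steps (steps 1–11 and 17–22); the side chain takes steps 12–16.

**Step 7 (key step).** The most likely failure is that the excited seven-membered vinylogous ester relaxes by twisting about its C=C bond and then dimerises or reverts instead of capturing acetylene, which is a poor and dilute 2π partner. The β,γ-unsaturated ketone of the adduct can also undergo secondary photoreaction (1,3-acyl shift), and the unmasked 1,5-dione can suffer double-bond migration or transannular aldol reaction. Fallback: from 9, irradiate in the presence of a large excess of 1,2-dichloroethene, a better and more concentrated partner that serves as an acetylene surrogate. This gives the dichlorocyclobutane F1. Reductive 1,2-dechlorination with zinc dust in ethanol then gives the cyclobutene 11, where the route is rejoined before the DDQ unmasking to 13.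

**Step 8.** The most likely failure is loss of chemoselectivity: competing or double methylenation at the C7 enone carbonyl, or Lewis-acid-induced enolisation of the 1,5-dione before the reagent has reacted. Fallback: from 13, add Me3SiCH2Li–CeCl3 at −78 °C, an addition governed by carbonyl electrophilicity in the way that favours saturated ketones over enones with hydride and organometal nucleophiles. This gives the β-hydroxysilane F2. Peterson elimination with catalytic p-TsOH in CH2Cl2 at 0 °C then returns to 14.

**Step 9.** The most likely failure is poor or reversed facial selectivity at C7, because the preferred conformation of the Z-cyclononenone cannot be predicted with confidence and nothing in the substrate directs the reagent. Fallback: from 14, reverse the order of C–O and C–C bond formation. Nucleophilic epoxidation of the enone (tBuOOH, DBU) gives the cis-epoxy ketone F3, with the peroxide entering from the ring periphery. MeMgBr then adds anti to the epoxide oxygen (chelation and Felkin control), which gives the cis epoxy alcohol with the facial sense opposite to that of the methyl-addition/directed-epoxidation order. The route is rejoined at 16 and step 10 is skipped.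

**Step 21.** The most likely failure is ring-opening of the lactolate to the hydroxy enal, followed by alkylation through the C13 alkoxide or elimination of the mesylate, or Payne migration if the C7 alkoxide forms. Fallback: from 27, use the acid-catalysed closure. Selective silylation of the primary C1 hydroxyl (Et3SiCl, imidazole, −40 °C) gives the silyl ether F7. Mesylation and elimination at C12 (MsCl, Et3N) gives the butenolide F8. Reduction with iBu2AlH gives the lactol F9. PPTS in CH2Cl2–MeOH at 0 °C then cleaves the primary triethylsilyl ether and lets the C1 hydroxyl replace the lactol hydroxyl under acetal exchange, kept short to limit furan formation. The route is rejoined at 31.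

**Step 14.** The most likely failure is incomplete discrimination between the two secondary hydroxyls (silylation at O14 or silyl migration), which would put the labile group on the wrong oxygen. Fallback: from 21, form the terminal 12,13-acetonide F4 under kinetic control (2-methoxypropene, PPTS, 0 °C). Silylate O14 and O15 with TBSOTf to give the bis-silyl ether F5. Hydrolyse the terminal acetonide (aq. AcOH) to the diol F6, and silylate both remaining hydroxyls with Et3SiCl. The route is rejoined at 23.

## Further compounds

F1 | step 7 | methyl 2-[(3S,4R)-3-{[(tert-butyldimethylsilyl)oxy]methyl}-8,9-dichloro-7-[(4-methoxybenzyl)oxy]-2-oxobicyclo[5.2.0]nonan-4-yl]acetate | O=C1C2C(Cl)C(Cl)C2(OCc3ccc(OC)cc3)CC[C@H](CC(=O)OC)[C@H]1CO[Si](C)(C)C(C)(C)C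
F2 | step 8 | C11 β-hydroxysilane: 13 with C11 as C(OH)CH2SiMe3 | C[Si](C)(C)CC1(O)C/C=C\C(=O)CC[C@H](CC(=O)OC)[C@H]1CO[Si](C)(C)C(C)(C)C
F3 | step 9 | 8,9-cis-epoxy C7 ketone (8R,9R) derived from 14 | C=C1C[C@H]2O[C@H]2C(=O)CC[C@H](CC(=O)OC)[C@H]1CO[Si](C)(C)C(C)(C)C
F4 | step 14 | (3R)-3-[(4R)-2,2-dimethyl-1,3-dioxolan-4-yl]-2-methylpropane-2,3-diol (12,13-acetonide of 21) | CC1(C)OC[C@H]([C@@H](O)C(C)(C)O)O1
F5 | step 14 | 14,15-bis-O-(tert-butyldimethylsilyl) ether of F4 | CC1(C)OC[C@H]([C@@H](O[Si](C)(C)C(C)(C)C)C(C)(C)O[Si](C)(C)C(C)(C)C)O1
F6 | step 14 | (2R,3R)-3,4-bis[(tert-butyldimethylsilyl)oxy]-4-methylpentane-1,2-diol | OC[C@@H](O)[C@@H](O[Si](C)(C)C(C)(C)C)C(C)(C)O[Si](C)(C)C(C)(C)C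
F7 | step 21 | C1 triethylsilyl ether of 27 | C=C1C[C@H]2O[C@H]2[C@@](C)(O)CC[C@H](C2C(O)[C@H]([C@@H](O[Si](C)(C)C(C)(C)C)C(C)(C)O[Si](C)(C)C(C)(C)C)OC2=O)[C@H]1CO[Si](CC)(CC)CC
F8 | step 21 | ring C butenolide with C1 triethylsilyl ether | C=C1C[C@H]2O[C@H]2[C@@](C)(O)CC[C@H](C2=C[C@H]([C@@H](O[Si](C)(C)C(C)(C)C)C(C)(C)O[Si](C)(C)C(C)(C)C)OC2=O)[C@H]1CO[Si](CC)(CC)CC
F9 | step 21 | ring C lactol with C1 triethylsilyl ether | C=C1C[C@H]2O[C@H]2[C@@](C)(O)CC[C@H](C2=C[C@H]([C@@H](O[Si](C)(C)C(C)(C)C)C(C)(C)O[Si](C)(C)C(C)(C)C)OC2O)[C@H]1CO[Si](CC)(CC)CC
A1 | alternative 1 | trisubstituted δ-lactone aldol from the conjugate addition–aldol (C4 and C12 epimers) | O=C1OC[C@@H](C(=C)CC#C[Si](C)(C)C)[C@H](CCC2(C)OCCO2)C1C(O)[C@H]3OC(C)(C)O[C@H]3C(C)(C)O[Si](CC)(CC)CC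
A2 | alternative 2 | ring C butenolide from the carbonylative closure | C=C1C/C=C\[C@@](C)(O[Si](CC)(CC)CC)CC[C@H](C2=C[C@H]([C@H]3OC(C)(C)OC3(C)C)OC2=O)[C@H]1CO[Si](C)(C)C(C)(C)C
A3 | alternative 3 | tricyclic 8,9-ene bis(triethylsilyl) ether from the Alder-ene closure | C=C1C/C=C\[C@@](C)(O)CC[C@@H]2C3=C[C@H]([C@@H](O[Si](CC)(CC)CC)C(C)(C)O[Si](CC)(CC)CC)O[C@@H]3OC[C@@H]12
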